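- Retrosynthesis: cut C3–C1′ (ring B leaves as an arylboronate), then O1–C2, C2–C3, C3–C4 and C4–C4a (ring C back to a phenol with C4a free), then C8–C8a and C6–C7 of ring A. This leaves a 2-alkyl-3-silyloxycyclobutenone and a prenyl-bearing siloxyalkyne; the cyclobutenone goes back to ketene and a second siloxyalkyne.
- Enabling feature: ring A (C4a, C5, C6, C7, C8, C8a) has no free position. Oxygen on C5, C7 and C8a alternates with the acyl carbon on C4a, the hydroxy-isopentenyl chain on C6 and the prenyl group on C8. A ketene carbonyl, an ynol ether and a 3-oxycyclobutenone deliver exactly this pattern, with O1 as the only free hydroxyl beside the only unsubstituted carbon.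
- Forward order: side-chain alkyne, then cyclobutenone; ring A by benzannulation; C4a acetylated by formylation, methyl addition and oxidation; ring C closed as a 3-iodochromone; ring B joined by cross-coupling; global desilylation.
- Stereochemistry: the single R carbinol centre comes from a catalytic asymmetric propargylation of methacrolein and is carried as a silyl ether; no later step touches it.

Key step: step 7

Assumption: (R)-TRIP is taken to direct the allenylboronate to the Re face of methacrolein, as it does with aromatic aldehydes, which gives the R alcohol; if the sense proved opposite, (S)-TRIP would be used. Ring A atoms carry the numbers of the final chromone throughout.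

Step 1
Reactants: 1 methacrolein (2-methylprop-2-enal); 2 allenylboronic acid pinacol ester
Product: 3 (R)-2-methylhex-1-en-5-yn-3-ol
Conditions: (R)-3,3′-bis(2,4,6-triisopropylphenyl)-1,1′-binaphthyl-2,2′-diyl hydrogen phosphate [(R)-TRIP] (5 mol%), 4 Å MS, toluene, −20 °C; aqueous work-up
Reagents that add atoms: none
Why: Chiral-phosphoric-acid-catalysed asymmetric propargylation of an aldehyde with an allenylboronate (SE2′ through a closed six-membered transition state), in which the phosphate binds the boronate oxygen and the formyl hydrogen and should expose the Re face, setting the R carbinol centre.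

Step 2
Reactants: 3 (R)-2-methylhex-1-en-5-yn-3-ol
Product: 4 (R)-3-(tert-butyldimethylsilyloxy)-2-methylhex-1-en-5-yne
Conditions: TBSCl, imidazole, DMF, rt
Reagents that add atoms: tert-butyldimethylsilyl chloride, CC(C)(C)[Si](C)(C)Cl
Why: Standard imidazole-promoted silylation of a secondary alcohol, which also removes the volatility problem of 3.

Step 3
Reactants: 4 (R)-3-(tert-butyldimethylsilyloxy)-2-methylhex-1-en-5-yne
Product: 7 (R)-3-(tert-butyldimethylsilyloxy)-2-methyl-6-(triisopropylsilyloxy)hex-1-en-5-yne, via lithium acetylide 5 (not isolated), via lithium ynolate 6 (not isolated)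
Conditions: n-BuLi, THF, −78 °C; LiOOt-Bu (from t-BuOOH and LiHMDS), −78 → 0 °C; TIPSOTf, −78 °C
Reagents that add atoms: tert-butyl hydroperoxide, CC(C)(C)OO; triisopropylsilyl triflate, CC(C)[Si](OS(=O)(=O)C(F)(F)F)(C(C)C)C(C)C
Why: Oxidation of a lithium acetylide with lithium tert-butylperoxide to the lithium ynolate, followed by O-silylation with a bulky silyl triflate, is an established route from terminal alkynes to triisopropylsilyl ynol ethers; the alkene and the silyl ether are inert.

Step 4
Reactants: 7 (R)-3-(tert-butyldimethylsilyloxy)-2-methyl-6-(triisopropylsilyloxy)hex-1-en-5-yne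
Product: 8 2-[(2R)-2-(tert-butyldimethylsilyloxy)-3-methylbut-3-enyl]-3-(triisopropylsilyloxy)cyclobut-2-en-1-one
Conditions: CH2=C=O (gas, from acetone pyrolysis), CH2Cl2, 0 °C → rt
Reagents that add atoms: ketene, C=C=O
Why: Ketene–ynol ether [2+2] cycloaddition, in which the nucleophilic chain-bearing alkyne carbon bonds to the ketene carbonyl carbon and the oxygen-bearing carbon to the CH2, so the chain arrives at C2, the silyloxy group at C3 and C4 stays CH2.

Step 5
Reactants: 9 4-methylpent-3-enoic acid
Product: 10 methyl 4-methylpent-3-enoate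
Conditions: MeI, K2CO3, DMF, rt
Reagents that add atoms: iodomethane, CI
Why: Carboxylate alkylation gives the ester without acid, which would lactonise this β,γ-unsaturated acid or move its double bond.

Step 6
Reactants: 10 methyl 4-methylpent-3-enoate
Product: 13 triisopropyl(5-methylhex-4-en-1-ynyloxy)silane, via dibromo enolate 11 (not isolated), via lithium ynolate 12 (not isolated)
Conditions: CH2Br2, LiTMP, THF, −78 °C; n-BuLi, −78 → 0 °C; TIPSCl, −78 °C → rt
Reagents that add atoms: dibromomethane, BrCBr; triisopropylsilyl chloride, CC(C)[Si](Cl)(C(C)C)C(C)C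
Why: Kowalski ester homologation (addition of LiCHBr2, enolisation, bromine–lithium exchange and 1,2-shift to the ynolate) followed by O-silylation is the standard preparation of siloxyalkynes from esters; addition to the ester at −78 °C should outrun deprotonation of the allylic α-position.

Step 7
Reactants: 8 2-[(2R)-2-(tert-butyldimethylsilyloxy)-3-methylbut-3-enyl]-3-(triisopropylsilyloxy)cyclobut-2-en-1-one; 13 triisopropyl(5-methylhex-4-en-1-ynyloxy)silane
Product: 18 4-[(2R)-2-(tert-butyldimethylsilyloxy)-3-methylbut-3-enyl]-2-(3-methylbut-2-enyl)-3,5-bis(triisopropylsilyloxy)phenol, via vinylketene 14 (not isolated), via 4-vinylcyclobutenone 15 (not isolated), via dienylketene 16 (not isolated), via cyclohexa-2,4-dienone 17 (not isolated)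
Conditions: 13 (1.3 equiv), toluene, 80 → 110 °C, sealed tube, Ar
Reagents that add atoms: none
Why: Heating opens 8 by 4π-electrocyclic cleavage of the C1–C4 bond to the siloxy vinylketene 14, whose ketene C=C adds 13 in a [2+2] step to give 15 and forms C8–C8a and C6–C7; 15 reopens to the dienylketene 16, which closes ring A by a thermally allowed disrotatory 6π-electrocyclisation (re-forming C4a–C8a) to 17 and tautomerises to the phenol. The closest known reaction is the Danheiser benzannulation of cyclobutenones with siloxyalkynes to resorcinol monosilyl ethers; the 3-silyloxy group on the cyclobutenone extends it to the phloroglucinol pattern and is the less documented part. No stereocentre is created (the quaternary carbon of 15 is lost on aromatisation) and the remote R carbinol centre is not involved. The selectivity needed is the orientation of the ketene–alkyne union, and the polarisation of the ynol ether secures it: its nucleophilic prenyl-bearing carbon bonds to the electrophilic ketene carbonyl carbon, so the prenyl group ends up next to the new hydroxyl and the silyloxy group next to the side-chain carbon. Only the dienylketene isomer with the ketene and the siloxyvinyl group cis can cyclise, and reversible opening of 15 should funnel material through it.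

Step 8
Reactants: 18 4-[(2R)-2-(tert-butyldimethylsilyloxy)-3-methylbut-3-enyl]-2-(3-methylbut-2-enyl)-3,5-bis(triisopropylsilyloxy)phenol
Product: 20 5-[(2R)-2-(tert-butyldimethylsilyloxy)-3-methylbut-3-enyl]-2-hydroxy-3-(3-methylbut-2-enyl)-4,6-bis(triisopropylsilyloxy)benzaldehyde, via salicyl alcohol 19 (not isolated)
Conditions: MgCl2, Et3N, (CH2O)n, MeCN, reflux
Reagents that add atoms: formaldehyde (as paraformaldehyde), C=O
Why: Magnesium-mediated ortho-formylation of a phenol (Casnati–Skattebøl), in which the magnesium phenoxide delivers formaldehyde to the only free ring carbon (C4a) and a second formaldehyde oxidises the salicyl alcohol by hydride transfer; silyl ethers and isolated alkenes are inert to MgCl2/Et3N.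

Step 9
Reactants: 20 5-[(2R)-2-(tert-butyldimethylsilyloxy)-3-methylbut-3-enyl]-2-hydroxy-3-(3-methylbut-2-enyl)-4,6-bis(triisopropylsilyloxy)benzaldehyde
Product: 21 4-[(2R)-2-(tert-butyldimethylsilyloxy)-3-methylbut-3-enyl]-2-(1-hydroxyethyl)-6-(3-methylbut-2-enyl)-3,5-bis(triisopropylsilyloxy)phenol (both carbinol epimers)
Conditions: MeMgBr (3 equiv), THF, −78 → 0 °C; NH4Cl work-up
Reagents that add atoms: methylmagnesium bromide, C[Mg]Br
Why: Grignard addition to a salicylaldehyde after deprotonation of the phenol by the first equivalent; the new carbinol centre is formed without control and is removed in the next step, and the low temperature and bulky triisopropylsilyl groups should prevent silyl migration to the alkoxide.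

Step 10
Reactants: 21 4-[(2R)-2-(tert-butyldimethylsilyloxy)-3-methylbut-3-enyl]-2-(1-hydroxyethyl)-6-(3-methylbut-2-enyl)-3,5-bis(triisopropylsilyloxy)phenol
Product: 22 1-{5-[(2R)-2-(tert-butyldimethylsilyloxy)-3-methylbut-3-enyl]-2-hydroxy-3-(3-methylbut-2-enyl)-4,6-bis(triisopropylsilyloxy)phenyl}ethanone
Conditions: Dess–Martin periodinane, pyridine, CH2Cl2, 0 °C
Reagents that add atoms: none
Why: Dess–Martin oxidation of a secondary benzylic alcohol under buffered, non-acidic conditions, which should avoid ionisation to an ortho-quinone methide; both positions ortho to the phenol are blocked, which disfavours ring oxidation.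

Step 11
Reactants: 22 1-{5-[(2R)-2-(tert-butyldimethylsilyloxy)-3-methylbut-3-enyl]-2-hydroxy-3-(3-methylbut-2-enyl)-4,6-bis(triisopropylsilyloxy)phenyl}ethanone
Product: 24 6-[(2R)-2-(tert-butyldimethylsilyloxy)-3-methylbut-3-enyl]-3-iodo-8-(3-methylbut-2-enyl)-5,7-bis(triisopropylsilyloxy)-4H-chromen-4-one, via enaminone 23 (not isolated)
Conditions: Me2NCH(OMe)2, toluene, 90 °C; concentrate; I2 (1.1 equiv), pyridine, CHCl3, 0 °C → rt
Reagents that add atoms: N,N-dimethylformamide dimethyl acetal, CN(C)C(OC)OC; iodine, II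
Why: Enaminone formation from a 2-hydroxyacetophenone followed by iodine-mediated cyclisation (α-iodination, attack of the phenol oxygen on the iminium carbon, loss of dimethylamine) is the standard entry to 3-iodochromones and closes ring C; the enaminone is far more nucleophilic than the two isolated alkenes.

Step 12
Reactants: 25 4-bromobenzene-1,3-diol
Product: 26 1-bromo-2,4-bis(triisopropylsilyloxy)benzene
Conditions: TIPSOTf, 2,6-lutidine, CH2Cl2, 0 °C → rt
Reagents that add atoms: triisopropylsilyl triflate, CC(C)[Si](OS(=O)(=O)C(F)(F)F)(C(C)C)C(C)C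
Why: Silylation of both phenols with a silyl triflate and a hindered base, the triflate being needed for the hydroxyl next to bromine.

Step 13
Reactants: 26 1-bromo-2,4-bis(triisopropylsilyloxy)benzene
Product: 27 2-[2,4-bis(triisopropylsilyloxy)phenyl]-4,4,5,5-tetramethyl-1,3,2-dioxaborolane
Conditions: B2pin2, PdCl2(dppf) (5 mol%), KOAc, 1,4-dioxane, 90 °C
Reagents that add atoms: bis(pinacolato)diboron, CC1(C)OB(OC1(C)C)B1OC(C)(C)C(C)(C)O1
Why: Miyaura borylation of an aryl bromide under weakly basic anhydrous conditions, which leaves aryl silyl ethers intact and avoids an ortho-silyloxy aryllithium.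

Step 14
Reactants: 24 6-[(2R)-2-(tert-butyldimethylsilyloxy)-3-methylbut-3-enyl]-3-iodo-8-(3-methylbut-2-enyl)-5,7-bis(triisopropylsilyloxy)-4H-chromen-4-one; 27 2-[2,4-bis(triisopropylsilyloxy)phenyl]-4,4,5,5-tetramethyl-1,3,2-dioxaborolane
Product: 28 3-[2,4-bis(triisopropylsilyloxy)phenyl]-6-[(2R)-2-(tert-butyldimethylsilyloxy)-3-methylbut-3-enyl]-8-(3-methylbut-2-enyl)-5,7-bis(triisopropylsilyloxy)-4H-chromen-4-one
Conditions: Pd(OAc)2 (5 mol%), SPhos (10 mol%), K3PO4, toluene/H2O, 80 °C
Reagents that add atoms: none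
Why: Suzuki–Miyaura coupling of a 3-iodochromone with an arylboronate is the usual way to form the C3–C1′ bond of isoflavones, and a bulky biarylphosphine on zerovalent palladium handles the ortho-substituted boronate; any silyl group lost here is removed in the next step anyway.

Step 15
Reactants: 28 3-[2,4-bis(triisopropylsilyloxy)phenyl]-6-[(2R)-2-(tert-butyldimethylsilyloxy)-3-methylbut-3-enyl]-8-(3-methylbut-2-enyl)-5,7-bis(triisopropylsilyloxy)-4H-chromen-4-one
Product: 29 3-(2,4-dihydroxyphenyl)-5,7-dihydroxy-6-[(2R)-2-hydroxy-3-methylbut-3-enyl]-8-(3-methylbut-2-enyl)-4H-chromen-4-one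
Conditions: TBAF, AcOH, THF, 0 °C → rt, Ar
Reagents that add atoms: none
Why: Fluoride-mediated desilylation removes the four aryl triisopropylsilyl ethers and the secondary tert-butyldimethylsilyl ether in one operation; the acetic acid buffer avoids both strong base (chromone opening, phenoxide oxidation) and strong acid (cyclisation of the prenyl group or the allylic alcohol onto a neighbouring phenol), and the carbinol centre is not affected.

Compound list
1 | methacrolein | C=C(C)C=O | starting material
2 | allenylboronic acid pinacol ester | C=C=CB1OC(C)(C)C(C)(C)O1 | starting material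
3 | (R)-2-methylhex-1-en-5-yn-3-ol | C=C(C)[C@H](O)CC#C | intermediate
4 | (R)-3-(tert-butyldimethylsilyloxy)-2-methylhex-1-en-5-yne | C=C(C)[C@H](O[Si](C)(C)C(C)(C)C)CC#C | intermediate
5 | lithium acetylide of 4 | C=C(C)[C@H](O[Si](C)(C)C(C)(C)C)CC#[C-].[Li+] | intermediate (not isolated)
6 | lithium (R)-4-(tert-butyldimethylsilyloxy)-5-methylhex-5-en-1-yn-1-olate | C=C(C)[C@H](O[Si](C)(C)C(C)(C)C)CC#C[O-].[Li+] | intermediate (not isolated)
7 | (R)-3-(tert-butyldimethylsilyloxy)-2-methyl-6-(triisopropylsilyloxy)hex-1-en-5-yne | C=C(C)[C@H](O[Si](C)(C)C(C)(C)C)CC#CO[Si](C(C)C)(C(C)C)C(C)C | intermediate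
8 | 2-[(2R)-2-(tert-butyldimethylsilyloxy)-3-methylbut-3-enyl]-3-(triisopropylsilyloxy)cyclobut-2-en-1-one | C=C(C)[C@H](O[Si](C)(C)C(C)(C)C)CC1=C(O[Si](C(C)C)(C(C)C)C(C)C)CC1=O | intermediate
9 | 4-methylpent-3-enoic acid | CC(C)=CCC(=O)O | starting material
10 | methyl 4-methylpent-3-enoate | CC(C)=CCC(=O)OC | intermediate
11 | lithium 1,1-dibromo-5-methylhexa-1,4-dien-2-olate | CC(C)=CCC([O-])=C(Br)Br.[Li+] | intermediate (not isolated)
12 | lithium 5-methylhex-4-en-1-yn-1-olate | CC(C)=CCC#C[O-].[Li+] | intermediate (not isolated)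
13 | triisopropyl(5-methylhex-4-en-1-ynyloxy)silane | CC(C)=CCC#CO[Si](C(C)C)(C(C)C)C(C)C | intermediate
14 | 2-[(2R)-2-(tert-butyldimethylsilyloxy)-3-methylbut-3-enyl]-3-(triisopropylsilyloxy)buta-1,3-dien-1-one (vinylketene) | C=C(C)[C@H](O[Si](C)(C)C(C)(C)C)CC(=C=O)C(=C)O[Si](C(C)C)(C(C)C)C(C)C | intermediate (not isolated)
15 | 4-[(2R)-2-(tert-butyldimethylsilyloxy)-3-methylbut-3-enyl]-2-(3-methylbut-2-enyl)-3-(triisopropylsilyloxy)-4-[1-(triisopropylsilyloxy)vinyl]cyclobut-2-en-1-one (both epimers at C4) | C=C(C)[C@H](O[Si](C)(C)C(C)(C)C)CC1(C(=C)O[Si](C(C)C)(C(C)C)C(C)C)C(=O)C(CC=C(C)C)=C1O[Si](C(C)C)(C(C)C)C(C)C | intermediate (not isolated)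
16 | (3E)-4-[(2R)-2-(tert-butyldimethylsilyloxy)-3-methylbut-3-enyl]-2-(3-methylbut-2-enyl)-3,5-bis(triisopropylsilyloxy)hexa-1,3,5-trien-1-one (dienylketene) | C=C(C)[C@H](O[Si](C)(C)C(C)(C)C)C/C(C(=C)O[Si](C(C)C)(C(C)C)C(C)C)=C(\O[Si](C(C)C)(C(C)C)C(C)C)C(CC=C(C)C)=C=O | intermediate (not isolated)
17 | 4-[(2R)-2-(tert-butyldimethylsilyloxy)-3-methylbut-3-enyl]-2-(3-methylbut-2-enyl)-3,5-bis(triisopropylsilyloxy)cyclohexa-2,4-dien-1-one | C=C(C)[C@H](O[Si](C)(C)C(C)(C)C)CC1=C(O[Si](C(C)C)(C(C)C)C(C)C)CC(=O)C(CC=C(C)C)=C1O[Si](C(C)C)(C(C)C)C(C)C | intermediate (not isolated)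
18 | 4-[(2R)-2-(tert-butyldimethylsilyloxy)-3-methylbut-3-enyl]-2-(3-methylbut-2-enyl)-3,5-bis(triisopropylsilyloxy)phenol | C=C(C)[C@H](O[Si](C)(C)C(C)(C)C)Cc1c(O[Si](C(C)C)(C(C)C)C(C)C)cc(O)c(CC=C(C)C)c1O[Si](C(C)C)(C(C)C)C(C)C | intermediate
19 | 4-[(2R)-2-(tert-butyldimethylsilyloxy)-3-methylbut-3-enyl]-2-(hydroxymethyl)-6-(3-methylbut-2-enyl)-3,5-bis(triisopropylsilyloxy)phenol (as its magnesium salt) | C=C(C)[C@H](O[Si](C)(C)C(C)(C)C)Cc1c(O[Si](C(C)C)(C(C)C)C(C)C)c(CO)c(O)c(CC=C(C)C)c1O[Si](C(C)C)(C(C)C)C(C)C | intermediate (not isolated)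
20 | 5-[(2R)-2-(tert-butyldimethylsilyloxy)-3-methylbut-3-enyl]-2-hydroxy-3-(3-methylbut-2-enyl)-4,6-bis(triisopropylsilyloxy)benzaldehyde | C=C(C)[C@H](O[Si](C)(C)C(C)(C)C)Cc1c(O[Si](C(C)C)(C(C)C)C(C)C)c(C=O)c(O)c(CC=C(C)C)c1O[Si](C(C)C)(C(C)C)C(C)C | intermediate
21 | 4-[(2R)-2-(tert-butyldimethylsilyloxy)-3-methylbut-3-enyl]-2-(1-hydroxyethyl)-6-(3-methylbut-2-enyl)-3,5-bis(triisopropylsilyloxy)phenol (carbinol epimers) | C=C(C)[C@H](O[Si](C)(C)C(C)(C)C)Cc1c(O[Si](C(C)C)(C(C)C)C(C)C)c(C(C)O)c(O)c(CC=C(C)C)c1O[Si](C(C)C)(C(C)C)C(C)C | intermediate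
22 | 1-{5-[(2R)-2-(tert-butyldimethylsilyloxy)-3-methylbut-3-enyl]-2-hydroxy-3-(3-methylbut-2-enyl)-4,6-bis(triisopropylsilyloxy)phenyl}ethanone | C=C(C)[C@H](O[Si](C)(C)C(C)(C)C)Cc1c(O[Si](C(C)C)(C(C)C)C(C)C)c(C(C)=O)c(O)c(CC=C(C)C)c1O[Si](C(C)C)(C(C)C)C(C)C | intermediate
23 | (E)-1-{5-[(2R)-2-(tert-butyldimethylsilyloxy)-3-methylbut-3-enyl]-2-hydroxy-3-(3-methylbut-2-enyl)-4,6-bis(triisopropylsilyloxy)phenyl}-3-(dimethylamino)prop-2-en-1-one | C=C(C)[C@H](O[Si](C)(C)C(C)(C)C)Cc1c(O[Si](C(C)C)(C(C)C)C(C)C)c(C(=O)/C=C/N(C)C)c(O)c(CC=C(C)C)c1O[Si](C(C)C)(C(C)C)C(C)C | intermediate (not isolated)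
24 | 6-[(2R)-2-(tert-butyldimethylsilyloxy)-3-methylbut-3-enyl]-3-iodo-8-(3-methylbut-2-enyl)-5,7-bis(triisopropylsilyloxy)-4H-chromen-4-one | C=C(C)[C@H](O[Si](C)(C)C(C)(C)C)Cc1c(O[Si](C(C)C)(C(C)C)C(C)C)c(CC=C(C)C)c2occ(I)c(=O)c2c1O[Si](C(C)C)(C(C)C)C(C)C | intermediate
25 | 4-bromobenzene-1,3-diol | Oc1ccc(Br)c(O)c1 | starting material
26 | 1-bromo-2,4-bis(triisopropylsilyloxy)benzene | Brc1ccc(O[Si](C(C)C)(C(C)C)C(C)C)cc1O[Si](C(C)C)(C(C)C)C(C)C | intermediate
27 | 2-[2,4-bis(triisopropylsilyloxy)phenyl]-4,4,5,5-tetramethyl-1,3,2-dioxaborolane | CC1(C)OB(c2ccc(O[Si](C(C)C)(C(C)C)C(C)C)cc2O[Si](C(C)C)(C(C)C)C(C)C)OC1(C)C | intermediate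
28 | 3-[2,4-bis(triisopropylsilyloxy)phenyl]-6-[(2R)-2-(tert-butyldimethylsilyloxy)-3-methylbut-3-enyl]-8-(3-methylbut-2-enyl)-5,7-bis(triisopropylsilyloxy)-4H-chromen-4-one | C=C(C)[C@H](O[Si](C)(C)C(C)(C)C)Cc1c(O[Si](C(C)C)(C(C)C)C(C)C)c(CC=C(C)C)c2occ(-c3ccc(O[Si](C(C)C)(C(C)C)C(C)C)cc3O[Si](C(C)C)(C(C)C)C(C)C)c(=O)c2c1O[Si](C(C)C)(C(C)C)C(C)C | intermediate
29 | 3-(2,4-dihydroxyphenyl)-5,7-dihydroxy-6-[(2R)-2-hydroxy-3-methylbut-3-enyl]-8-(3-methylbut-2-enyl)-4H-chromen-4-one | C=C(C)[C@H](O)Cc1c(O)c(CC=C(C)C)c2occ(-c3ccc(O)cc3O)c(=O)c2c1O | target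

Count and risks
Total steps: 15. Longest linear sequence: 11 steps (1, 2, 3, 4, 7, 8, 9, 10, 11, 14, 15).

The three steps most likely to fail, in order of risk:

First, step 7 (benzannulation). What may go wrong: at 80–110 °C the siloxy vinylketene may be lost to dimerisation or to acylation of the phenol as it forms, and long heating may cleave the vinylogous silyl ester before the cascade is complete. Fallback for step 7, setting out from 8 and 13 and coming back at 18: the bimolecular ketene capture is separated from the aromatisation. Cyclobutenone 8 is irradiated (Pyrex-filtered medium-pressure mercury lamp) at room temperature in the presence of 13, so that a photochemical ring opening gives 14 and the [2+2] step gives 15 while no phenol is present. 15 is then freed from excess 13 and heated alone in dilute toluene, where only the unimolecular steps through 16 and 17 to 18 remain. This two-stage photochemical and thermal sequence passes only through numbered compounds of the route, so no new compound arises and the entry for this fallback is F0 with no compound.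

Second, step 8 (ortho-formylation). What may go wrong: the magnesium-bound formaldehyde may not reach C4a, which lies between the O–Mg group and a bulky silyloxy group, so that the phenol is recovered or decomposes slowly at reflux. Fallback for step 8, setting out from 18 and coming back at 22: the carbon is brought in through a halogen instead. Bromination of 18 with NBS in CH2Cl2 at −78 °C should give 2-bromo-4-[(2R)-2-(tert-butyldimethylsilyloxy)-3-methylbut-3-enyl]-6-(3-methylbut-2-enyl)-3,5-bis(triisopropylsilyloxy)phenol F1. Bromophenol F1 is deprotonated at oxygen with MeLi, subjected to bromine–lithium exchange with t-BuLi in THF at −78 °C and trapped with N-methoxy-N-methylacetamide, which should give acetophenone 22 directly. Steps 9 and 10 are then not needed.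

Third, step 11 (enaminone formation and iodocyclisation). What may go wrong: iodine may be diverted to the prenyl double bond with participation of the free O1 hydroxyl (iodoetherification), or to the isopropenyl group, before the enaminone has cyclised. Fallback for step 11, setting out from 22 and 26 and coming back at 28: ring B is attached before ring C is closed and no electrophilic halogen is used. Palladium-catalysed α-arylation of ketone 22 with bromide 26 (Pd(OAc)2, XPhos, NaOt-Bu in excess to cover the phenol, toluene, 80 °C) should give 1-{5-[(2R)-2-(tert-butyldimethylsilyloxy)-3-methylbut-3-enyl]-2-hydroxy-3-(3-methylbut-2-enyl)-4,6-bis(triisopropylsilyloxy)phenyl}-2-[2,4-bis(triisopropylsilyloxy)phenyl]ethanone F2. Heating deoxybenzoin F2 with Me2NCH(OMe)2 in toluene should close the pyranone to 28. Steps 13 and 14 are then not needed.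

Further compounds
F0 | step 7 | none | none
F1 | step 8 | 2-bromo-4-[(2R)-2-(tert-butyldimethylsilyloxy)-3-methylbut-3-enyl]-6-(3-methylbut-2-enyl)-3,5-bis(triisopropylsilyloxy)phenol | C=C(C)[C@H](O[Si](C)(C)C(C)(C)C)Cc1c(O[Si](C(C)C)(C(C)C)C(C)C)c(Br)c(O)c(CC=C(C)C)c1O[Si](C(C)C)(C(C)C)C(C)C
F2 | step 11 | 1-{5-[(2R)-2-(tert-butyldimethylsilyloxy)-3-methylbut-3-enyl]-2-hydroxy-3-(3-methylbut-2-enyl)-4,6-bis(triisopropylsilyloxy)phenyl}-2-[2,4-bis(triisopropylsilyloxy)phenyl]ethanone | C=C(C)[C@H](O[Si](C)(C)C(C)(C)C)Cc1c(O[Si](C(C)C)(C(C)C)C(C)C)c(C(=O)Cc2ccc(O[Si](C(C)C)(C(C)C)C(C)C)cc2O[Si](C(C)C)(C(C)C)C(C)C)c(O)c(CC=C(C)C)c1O[Si](C(C)C)(C(C)C)C(C)C
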